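Germacrane numbering is used. The ten-membered ring hides a 1,5-diene relationship: C9–C10=C1 on one side and the C6 oxygen with C7–C8 on the other, so C8 is a homoallylic carbinol 1,3 to O6. Cutting C8–C9 and joining C1–C6 contracts the ring to a cyclohexenol, the adduct of (R)-isopiperitenone and a (Z)-β-alkoxyvinyl metal. One anionic oxy-Cope rearrangement then forms C8–C9, enlarges six atoms to ten, sets the (E)-C1=C10 alkene, relays the C1 stereocentre to C8 and, on protonation, fixes C7. The cis C4=C5 bond inherited from the small ring is inverted afterwards. Outer-face reduction sets C6.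

Key step: step 8

Numbering: C1H=C10(CH3), C2H2, C3H2, C4(CH3)=C5H, C6 (hydroxyl), C7 (isopropyl), C8 (ester oxygen), C9H2. C14 and C15 are the methyl groups on C10 and C4.
Assumption: commercial (S)-(−)-limonene of high enantiomeric purity is the only source of absolute configuration.
Handling remark: all (E,E)-dienes from 22 onward are kept at or below room temperature and away from strong acid. This avoids Cope rearrangement and transannular cyclisation.

Step 1
Reactants: 1 (S)-(−)-limonene
Product: 2 (4S)-limonene 1,2-oxide (cis/trans mixture)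
Conditions: mCPBA (1 equiv), NaHCO3, CH2Cl2, 0 °C
Reagents that add atoms: 3-chloroperbenzoic acid, O=C(OO)c1cccc(Cl)c1
Why: Prilezhaev epoxidation picks the more electron-rich trisubstituted ring alkene over the isopropenyl group, and the two new centres need no control because step 3 erases them.

Step 2
Reactants: 2 (4S)-limonene 1,2-oxide
Product: 5 (4S)-p-mentha-2,8-dien-1-ol (both C1 epimers), via hydroxy selenide 3 (not isolated), via selenoxide 4 (not isolated)
Conditions: PhSeSePh, NaBH4, EtOH, reflux; then 30% H2O2, THF, 0 °C to rt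
Reagents that add atoms: diphenyl diselenide, c1ccc(cc1)[Se][Se]c1ccccc1 (selenium of 3 and 4); hydrogen peroxide, OO (selenoxide oxygen of 4)
Why: SN2 opening of the oxirane by selenolate at the secondary carbon is followed by selenoxide syn-elimination, which can only run away from the fully substituted carbinol carbon, so the tertiary allylic alcohol forms with the isopropenyl-bearing centre untouched.

Step 3
Reactants: 5 (4S)-p-mentha-2,8-dien-1-ol
Product: 6 (R)-(−)-isopiperitenone
Conditions: pyridinium chlorochromate (C5H5NH[CrO3Cl]), NaOAc, 4 Å molecular sieves, CH2Cl2, rt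
Reagents that add atoms: pyridinium chlorochromate, [O-][Cr](=O)(=O)Cl.c1cc[nH+]cc1
Why: In the Babler–Dauben oxidative transposition the tertiary allylic chromate ester undergoes a [3,3]-shift and the secondary chromate is oxidised to the enone, so both carbinol epimers converge on one ketone whose stereocentre comes from limonene (the buffer guards against epimerisation).

Step 4
Reactants: 7 3-methylbutanal; 8 4-methoxybenzyl alcohol (2 equiv)
Product: 9 3-methylbutanal bis(4-methoxybenzyl) acetal
Conditions: PPTS (cat.), benzene, Dean–Stark, reflux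
Reagents that add atoms: none
Why: Acid-catalysed acetalisation is driven by azeotropic removal of water, and the weak acid avoids self-etherification of the benzylic alcohol.

Step 5
Reactants: 9 3-methylbutanal bis(4-methoxybenzyl) acetal
Product: 10 4-methoxybenzyl 3-methylbut-1-enyl ether (E/Z mixture)
Conditions: TMSOTf, i-Pr2NEt, CH2Cl2, −20 °C to rt
Reagents that add atoms: none
Why: In this silyl-triflate-mediated acetal-to-enol-ether elimination the Lewis acid ionises one alkoxy group and the hindered amine removes the β-proton of the oxocarbenium ion.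

Step 6
Reactants: 10 4-methoxybenzyl 3-methylbut-1-enyl ether
Product: 12 (Z)-2-bromo-3-methylbut-1-enyl 4-methoxybenzyl ether, via dibromide 11 (not isolated)
Conditions: Br2, CH2Cl2, −78 °C; then DBU, −78 °C to rt
Reagents that add atoms: bromine, BrBr
Why: Bromine adds to the enol ether much faster than to the anisyl ring at −78 °C, and dehydrobromination through the oxocarbenium ion favours the isomer with the alkoxy group trans to isopropyl (Br cis to O), while any E isomer is harmless because its lithio derivative destroys itself by anti β-elimination in step 7.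

Step 7
Reactants: 12 (Z)-2-bromo-3-methylbut-1-enyl 4-methoxybenzyl ether; 6 (R)-(−)-isopiperitenone
Product: 15 (1R,6R)-1-[(Z)-1-(4-methoxybenzyloxy)-3-methylbut-1-en-2-yl]-3-methyl-6-(prop-1-en-2-yl)cyclohex-2-en-1-ol, via vinyllithium 13 (not isolated), via organocerium reagent 14 (not isolated)
Conditions: t-BuLi (2 equiv), Et2O, −78 °C; anhydrous CeCl3, THF, −78 °C; then 6, −78 °C; aq. NaHCO3 work-up, Et3N-deactivated silica
Reagents that add atoms: cerium trichloride, Cl[Ce](Cl)Cl (cerium and chlorine of 14)
Why: Bromine–lithium exchange runs with retention and the cis alkoxy oxygen chelates lithium in a geometry that cannot undergo anti β-elimination, the weakly basic organocerium reagent favours 1,2-addition over enolisation of the epimerisable ketone, and attack anti to the neighbouring isopropenyl group (equatorial attack) sets the carbinol centre C6 with the two alkenyl groups trans.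

Step 8
Reactants: 15 (1R,6R)-1-[(Z)-1-(4-methoxybenzyloxy)-3-methylbut-1-en-2-yl]-3-methyl-6-(prop-1-en-2-yl)cyclohex-2-en-1-ol
Product: 18 (1(10)E,4Z,7R,8S)-8-(4-methoxybenzyloxy)germacra-1(10),4-dien-6-one, via potassium alkoxide 16 (not isolated), via potassium enolate 17 (not isolated)
Conditions: KH, 18-crown-6, THF, 0 °C to rt; then −78 °C, AcOH in THF
Reagents that add atoms: none
Why: Potassium alkoxide 16 undergoes an anionic oxy-Cope [3,3]-sigmatropic rearrangement of the C9=C10–C1–C6–C7=C8 diene, the closest known reaction type being the ring expansion of 1,2-dialkenylcyclohexanols to cyclodec-5-enones. The ten-membered ring is closed by ring enlargement, the C8–C9 σ-bond forming while the C1–C6 bond of the cyclohexene breaks (six to ten atoms), driven by formation of enolate 17. With the two alkenyl groups trans-diequatorial only one chair transition state is open, the boat is disfavoured because it eclipses the C10 methyl and C7 isopropyl groups, and the equatorial C1–C2 bond gives the (E)-C1=C10 alkene. C8 is set by suprafacial chirality transfer from C1 (R) through this chair together with the Z geometry of the enol ether (alkoxy group axial), which should give 8S. C7 is set on quenching, because the tetrasubstituted enolate is an in-ring E alkene that offers only its outer face to the proton, which places isopropyl trans to the C8 oxygen, also the more stable diequatorial arrangement. The step needs the β-alkoxy enolate to survive without E1cB loss, which is helped by the C8–O bond lying near the nodal plane of the enolate (the aligned bond is the new C8–C9 bond), by the low temperature that 18-crown-6 allows and by the cold acidic quench, while C4=C5 stays cis as in the six-membered ring.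

Step 9
Reactants: 18 (1(10)E,4Z,7R,8S)-8-(4-methoxybenzyloxy)germacra-1(10),4-dien-6-one
Product: 20 (1(10)E,5Z,7R,8S)-8-(4-methoxybenzyloxy)-4-(trimethylstannyl)-6-(trimethylsilyloxy)germacra-1(10),5-diene (C4 not assigned), via lithium enolate 19 (not isolated)
Conditions: Me3SnLi (from Me3SnSnMe3 and MeLi), THF, −78 °C; then Me3SiCl, Et3N, −78 to 0 °C
Reagents that add atoms: trimethylstannyllithium, [Li][Sn](C)(C)C; chlorotrimethylsilane, C[Si](C)(C)Cl
Why: Conjugate addition of the soft stannyl anion to the β,β-disubstituted enone from the outer ring face and O-silylation of the enolate turn sp2 C4 into a rotatable sp3 centre, and C7 and C8 stay untouched because the enolate lies on the C5 side.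

Step 10
Reactants: 20 β-stannyl silyl enol ether
Product: 22 (1(10)E,4E,7R,8S)-8-(4-methoxybenzyloxy)germacra-1(10),4-dien-6-one, via silyloxy stannyl ketone 21 (not isolated)
Conditions: mCPBA (1 equiv), CH2Cl2, −78 to 0 °C
Reagents that add atoms: 3-chloroperbenzoic acid, O=C(OO)c1cccc(Cl)c1 (C5 oxygen of 21)
Why: Rubottom-type oxidation should place oxygen on C5 from the same outer face that tin took at C4 (net syn addition across the former cis alkene), so anti β-elimination of the stannyl and silyloxy groups (tin analogue of the acid Peterson elimination) returns the enone with inverted E geometry, and the silyl enol ether outcompetes C1=C10 for the single equivalent of peracid.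

Step 11
Reactants: 22 (1(10)E,4E,7R,8S)-8-(4-methoxybenzyloxy)germacra-1(10),4-dien-6-one
Product: 23 (1(10)E,4E,7R,8S)-8-hydroxygermacra-1(10),4-dien-6-one
Conditions: DDQ, CH2Cl2–pH 7 buffer, 0 °C
Reagents that add atoms: none
Why: Oxidative cleavage of the electron-rich 4-methoxybenzyl ether by DDQ under buffered conditions spares both alkenes and the acid- and base-sensitive β-hydroxy ketone.

Step 12
Reactants: 23 (1(10)E,4E,7R,8S)-8-hydroxygermacra-1(10),4-dien-6-one; 24 (E)-4-acetoxycinnamic acid
Product: 26 (1(10)E,4E,7R,8S)-6-oxogermacra-1(10),4-dien-8-yl (E)-4-acetoxycinnamate, via acid chloride 25 (not isolated)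
Conditions: 24, (COCl)2, DMF (cat.), CH2Cl2, 0 °C to rt, concentrate; then 23, pyridine, DMAP (cat.), CH2Cl2, 0 °C to rt
Reagents that add atoms: oxalyl chloride, O=C(Cl)C(=O)Cl (chlorine of 25)
Why: In this acylation with an acid chloride the C6 ketone serves as the mask of the C6 hydroxyl so only O8 can react, the acid chloride outruns acetyl transfer from the aryl acetate, and the equatorial C8–O bond is not aligned for E1cB loss.

Step 13
Reactants: 26 (1(10)E,4E,7R,8S)-6-oxogermacra-1(10),4-dien-8-yl (E)-4-acetoxycinnamate
Product: 27 (1(10)E,4E,6S,7S,8S)-6-hydroxygermacra-1(10),4-dien-8-yl (E)-4-acetoxycinnamate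
Conditions: NaBH4, CeCl3·7H2O, MeOH–THF, −78 °C
Reagents that add atoms: none
Why: In the Luche 1,2-reduction the crown conformation with isopropyl and acyloxy groups equatorial shields the inner face of the s-cis enone with the C14 and C15 methyl groups, so hydride should enter from the outer face and give the axial 6S alcohol, while both esters are left alone.

Step 14
Reactants: 27 (1(10)E,4E,6S,7S,8S)-6-hydroxygermacra-1(10),4-dien-8-yl (E)-4-acetoxycinnamate
Product: 28 target, (1(10)E,4E,6S,7S,8S)-6-hydroxygermacra-1(10),4-dien-8-yl (E)-4-hydroxycinnamate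
Conditions: NH4OAc, MeOH–H2O, rt
Reagents that add atoms: none
Why: The aryl acetate is a far better acyl donor than the hindered secondary cinnamate, so neutral solvolysis frees the phenol selectively, and the trans-1,3 arrangement of O6 and O8 disfavours acyl migration.

Compound list
1 | (S)-(−)-limonene | CC1=CC[C@H](CC1)C(=C)C | starting material
2 | (4S)-limonene 1,2-oxide, cis/trans mixture | CC12OC1C[C@H](CC2)C(=C)C | intermediate
3 | (4S)-1-methyl-2-(phenylselanyl)-4-(prop-1-en-2-yl)cyclohexan-1-ol | CC1(O)C([Se]c2ccccc2)C[C@H](CC1)C(=C)C | intermediate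
4 | selenoxide of 3 | CC1(O)C([Se](=O)c2ccccc2)C[C@H](CC1)C(=C)C | intermediate
5 | (4S)-p-mentha-2,8-dien-1-ol, both C1 epimers | CC1(O)C=C[C@H](CC1)C(=C)C | intermediate
6 | (R)-(−)-isopiperitenone, (6R)-3-methyl-6-(prop-1-en-2-yl)cyclohex-2-en-1-one | CC1=CC(=O)[C@H](CC1)C(C)=C | intermediate
7 | 3-methylbutanal | CC(C)CC=O | starting material
8 | 4-methoxybenzyl alcohol | COc1ccc(CO)cc1 | starting material
9 | 3-methylbutanal bis(4-methoxybenzyl) acetal | CC(C)CC(OCc1ccc(OC)cc1)OCc1ccc(OC)cc1 | intermediate
10 | 4-methoxybenzyl 3-methylbut-1-enyl ether, E/Z mixture | CC(C)C=COCc1ccc(OC)cc1 | intermediate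
11 | 1,2-dibromo-3-methylbutyl 4-methoxybenzyl ether | CC(C)C(Br)C(Br)OCc1ccc(OC)cc1 | intermediate
12 | (Z)-2-bromo-3-methylbut-1-enyl 4-methoxybenzyl ether | Br/C(C(C)C)=C\OCc1ccc(OC)cc1 | intermediate
13 | (E)-1-(4-methoxybenzyloxy)-3-methylbut-1-en-2-yllithium | [Li]/C(C(C)C)=C\OCc1ccc(OC)cc1 | intermediate
14 | dichloro[(Z)-1-(4-methoxybenzyloxy)-3-methylbut-1-en-2-yl]cerium | Cl[Ce](Cl)/C(C(C)C)=C\OCc1ccc(OC)cc1 | intermediate
15 | (1R,6R)-1-[(Z)-1-(4-methoxybenzyloxy)-3-methylbut-1-en-2-yl]-3-methyl-6-(prop-1-en-2-yl)cyclohex-2-en-1-ol | CC1=C[C@](O)(/C(C(C)C)=C\OCc2ccc(OC)cc2)[C@H](CC1)C(C)=C | intermediate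
16 | potassium alkoxide of 15 | CC1=C[C@]([O-])(/C(C(C)C)=C\OCc2ccc(OC)cc2)[C@H](CC1)C(C)=C.[K+] | intermediate
17 | potassium C6=C7 enolate of 18 (C5 trans to C8) | C/C1=C/C([O-])=C(C(C)C)/[C@@H](OCc2ccc(OC)cc2)C/C(C)=C/CC1.[K+] | intermediate
18 | (1(10)E,4Z,7R,8S)-8-(4-methoxybenzyloxy)germacra-1(10),4-dien-6-one | C/C1=C/C(=O)[C@H](C(C)C)[C@@H](OCc2ccc(OC)cc2)C/C(C)=C/CC1 | intermediate
19 | lithium C5=C6 enolate bearing Me3Sn at C4 (C4 not assigned) | CC1([Sn](C)(C)C)/C=C([O-])/[C@H](C(C)C)[C@@H](OCc2ccc(OC)cc2)C/C(C)=C/CC1.[Li+] | intermediate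
20 | 4-trimethylstannyl 6-trimethylsilyloxy 1(10),5-diene (C4 not assigned) | CC1([Sn](C)(C)C)/C=C(O[Si](C)(C)C)/[C@H](C(C)C)[C@@H](OCc2ccc(OC)cc2)C/C(C)=C/CC1 | intermediate
21 | 5-trimethylsilyloxy-4-trimethylstannyl ketone (C4, C5 not assigned; Sn and O added to the same face) | CC1([Sn](C)(C)C)C(O[Si](C)(C)C)C(=O)[C@H](C(C)C)[C@@H](OCc2ccc(OC)cc2)C/C(C)=C/CC1 | intermediate
22 | (1(10)E,4E,7R,8S)-8-(4-methoxybenzyloxy)germacra-1(10),4-dien-6-one | C/C1=C\C(=O)[C@H](C(C)C)[C@@H](OCc2ccc(OC)cc2)C/C(C)=C/CC1 | intermediate
23 | (1(10)E,4E,7R,8S)-8-hydroxygermacra-1(10),4-dien-6-one | C/C1=C\C(=O)[C@H](C(C)C)[C@@H](O)C/C(C)=C/CC1 | intermediate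
24 | (E)-4-acetoxycinnamic acid | CC(=O)Oc1ccc(/C=C/C(=O)O)cc1 | starting material
25 | (E)-4-acetoxycinnamoyl chloride | CC(=O)Oc1ccc(/C=C/C(=O)Cl)cc1 | intermediate
26 | (1(10)E,4E,7R,8S)-6-oxogermacra-1(10),4-dien-8-yl (E)-4-acetoxycinnamate | C/C1=C\C(=O)[C@H](C(C)C)[C@@H](OC(=O)/C=C/c2ccc(OC(C)=O)cc2)C/C(C)=C/CC1 | intermediate
27 | (1(10)E,4E,6S,7S,8S)-6-hydroxygermacra-1(10),4-dien-8-yl (E)-4-acetoxycinnamate | C/C1=C\[C@H](O)[C@H](C(C)C)[C@@H](OC(=O)/C=C/c2ccc(OC(C)=O)cc2)C/C(C)=C/CC1 | intermediate
28 | (1(10)E,4E,6S,7S,8S)-6-hydroxygermacra-1(10),4-dien-8-yl (E)-4-hydroxycinnamate | C/C1=C\[C@H](O)[C@H](C(C)C)[C@@H](OC(=O)/C=C/c2ccc(O)cc2)C/C(C)=C/CC1 | target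

Total step count: 14.
Longest linear sequence: 11 steps (1, 2, 3, 7, 8, 9, 10, 11, 12, 13, 14).

Steps most likely to fail

**Step 8.**
- What may go wrong: the C8 alkoxide may be lost from enolate 17 by E1cB elimination during the time the rearrangement needs. Leakage through a boat-like transition state would also erode the chirality transfer.
- The fallback sets out from 15 and comes back at 18.
- The elimination is allowed to run to completion (KH, 18-crown-6, THF, 40 °C). This should give, still by the same ring enlargement, the cross-conjugated (1(10)E,4Z)-germacra-1(10),4,7-trien-6-one F1.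
- The C8 oxygen is then put back under catalyst control. Copper-catalysed enantioselective conjugate borylation of the less substituted C7=C8 enone (CuCl, NaOt-Bu, a chiral ferrocenyl bisphosphine, B2pin2, MeOH, THF) should give the 8-(pinacolatoboryl) ketone F2.
- Oxidation with retention (NaBO3·4H2O, THF–H2O) leads to the (4Z)-8-hydroxy ketone F3.
- Protection with 4-methoxybenzyl trichloroacetimidate and La(OTf)3 returns 18.

**Step 10.**
- What may go wrong: control of the alkene geometry is poor if the peracid is not confined to the face that tin occupies, or if part of the elimination runs syn. Either case regenerates the cis enone. Competing epoxidation of C1=C10 is a further risk.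
- The fallback sets out from 18 and comes back at 22. It replaces addition–elimination by a stereospecific olefin inversion.
- Luche reduction gives the (4Z)-allylic alcohol F4, whose C6 configuration is of no consequence.
- Hydroxyl-directed epoxidation (VO(acac)2, t-BuOOH, CH2Cl2, 0 °C) gives the cis-4,5-epoxy alcohol F5.
- SN2 opening at C5 with LiPPh2, then MeI, forms a betaine. Its syn-elimination should give the (4E)-allylic alcohol F6.
- MnO2 in CH2Cl2 then oxidises F6 to 22.

**Step 13.**
- What may go wrong: facial selectivity at C6 is poor if conformers other than the crown are populated. Conjugate reduction may also compete.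
- The fallback sets out from 23 and comes back at 27. It replaces outer-face attack by intramolecular hydride delivery.
- Saksena–Evans reduction (Me4NBH(OAc)3, MeCN–AcOH, −30 °C) binds boron to O8 and delivers hydride to C6 from the face that carries O8. This should give the 1,3-anti (6S,7R,8S)-germacra-1(10),4-diene-6,8-diol F7.
- Site-selective acylation of the equatorial, non-allylic C8 hydroxyl with acid chloride 25 (pyridine, CH2Cl2, −20 °C) then gives 27.

Further compounds
F1 | step 8 | (1(10)E,4Z)-germacra-1(10),4,7-trien-6-one (C7=C8 geometry not assigned) | C/C1=C/C(=O)C(C(C)C)=CC/C(C)=C/CC1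
F2 | step 8 | (1(10)E,4Z)-8-(4,4,5,5-tetramethyl-1,3,2-dioxaborolan-2-yl)germacra-1(10),4-dien-6-one, same spatial arrangement at C7 and C8 as 18 | C/C1=C/C(=O)[C@H](C(C)C)[C@@H](B2OC(C)(C)C(C)(C)O2)C/C(C)=C/CC1
F3 | step 8 | (1(10)E,4Z,7R,8S)-8-hydroxygermacra-1(10),4-dien-6-one | C/C1=C/C(=O)[C@H](C(C)C)[C@@H](O)C/C(C)=C/CC1
F4 | step 10 | (1(10)E,4Z)-8-(4-methoxybenzyloxy)germacra-1(10),4-dien-6-ol (C6 not assigned) | C/C1=C/C(O)[C@H](C(C)C)[C@@H](OCc2ccc(OC)cc2)C/C(C)=C/CC1
F5 | step 10 | cis-4,5-epoxy-8-(4-methoxybenzyloxy)germacr-1(10)-en-6-ol (one oxirane face drawn, C6 not assigned) | C2[C@@]1(C)O[C@H]1C(O)[C@H](C(C)C)[C@@H](OCc3ccc(OC)cc3)C/C(C)=C/C2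
F6 | step 10 | (1(10)E,4E)-8-(4-methoxybenzyloxy)germacra-1(10),4-dien-6-ol (C6 not assigned) | C/C1=C\C(O)[C@H](C(C)C)[C@@H](OCc2ccc(OC)cc2)C/C(C)=C/CC1
F7 | step 13 | (1(10)E,4E,6S,7R,8S)-germacra-1(10),4-diene-6,8-diol | C/C1=C\[C@H](O)[C@H](C(C)C)[C@@H](O)C/C(C)=C/CC1
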